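The butenolide ring (O1, C2–C5) is read as an opened benzene. The lactone carbonyl C2, C3(OMe), C4(aryl), C5(CO2Me) and the exocyclic benzylic CH2 are five consecutive ring carbons of a 2-aryl-3-methoxy-4,5-dihydroxybenzoate, and the sixth becomes an expendable carboxyl. Cleaving the C(OH)–C(OH) bond of this flat biaryl catechol gives a cis,cis-muconic system. Its methoxy-side carboxylate closes onto the ester-bearing alkene carbon under a chiral amine–squaramide, forming O1–C5, the ring, the quaternary stereocentre and a CH2CO2H handle in one operation. Nickel-catalysed decarboxylative arylation then swaps that carboxyl for the (R)-chromanol ring, made by Jacobsen–Katsuki epoxidation, and hydrogenolysis ends the route.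

Key step: step 4

Assumption: the sense of induction of the squaramide cannot be foreseen. Both pseudoenantiomers (from quinidine and from quinine) are available, and the one that delivers (R)-11 is the one meant in step 4.
Numbering in the text: butenolide O1, C2 (C=O), C3 (OMe), C4 (aryl), C5 (quaternary). Systematic names use 2,5-dihydrofuran numbering.

Step 1
Reactants: 1 methyl 3,4-dihydroxy-5-methoxybenzoate
Product: 2 methyl 3,4-bis[(tert-butyldimethylsilyl)oxy]-5-methoxybenzoate
Conditions: TBSCl (2.5 equiv), imidazole (5 equiv), DMF, rt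
Reagents that add atoms: tert-butyldimethylsilyl chloride, CC(C)(C)[Si](C)(C)Cl
Why: Imidazole-promoted O-silylation caps both phenols with groups that are orthogonal to benzyl ethers and whose bulk and poor donor ability are needed to steer the next step.

Step 2
Reactants: 2 methyl 3,4-bis[(tert-butyldimethylsilyl)oxy]-5-methoxybenzoate; 3 4-bromo-1,2-bis(benzyloxy)benzene
Product: 6 methyl 2-[3,4-bis(benzyloxy)phenyl]-4,5-bis[(tert-butyldimethylsilyl)oxy]-3-methoxybenzoate, via arylmagnesium chloride 4 (not isolated), via arylzinc chloride 5 (not isolated)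
Conditions: TMPMgCl·LiCl (1.3 equiv), THF, 0 °C; ZnCl2 (1.4 equiv), 0 °C to rt; then 3, Pd(OAc)2 (2 mol%), SPhos (4 mol%), 50 °C
Reagents that add atoms: none
Why: Directed ortho-magnesiation with a hindered TMP amide base, zinc transmetalation and Negishi coupling: the ring C–H flanked by the ester and the methoxy oxygen is acidified and pre-coordinated by both groups while the other ortho C–H is screened by the bulky, non-coordinating OTBS group, so the regiochemistry that electrophilic halogenation of such gallates would be expected to miss (attack para to OMe) is enforced, and the base-free coupling keeps the silyl ethers intact.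

Step 3
Reactants: 6 methyl 2-[3,4-bis(benzyloxy)phenyl]-4,5-bis[(tert-butyldimethylsilyl)oxy]-3-methoxybenzoate
Product: 7 methyl 2-[3,4-bis(benzyloxy)phenyl]-4,5-dihydroxy-3-methoxybenzoate
Conditions: KHF2 (2.5 equiv), MeOH, rt, argon
Reagents that add atoms: none
Why: Fluoride-driven desilylation with bifluoride cleaves phenolic silyl ethers in a slightly acidic medium that spares the methyl ester and the benzyl ethers and protects the liberated catechol from air oxidation.

Step 4
Reactants: 7 methyl 2-[3,4-bis(benzyloxy)phenyl]-4,5-dihydroxy-3-methoxybenzoate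
Product: 11 2-[(2R)-3-[3,4-bis(benzyloxy)phenyl]-4-methoxy-2-(methoxycarbonyl)-5-oxo-2,5-dihydrofuran-2-yl]acetic acid, via o-quinone 8 (not isolated), via muconic anhydride 9 (not isolated), via cis,cis-muconic diacid 10 (not isolated)
Conditions: (a) Ag2O, 4 Å molecular sieves, CH2Cl2, 0 °C, filter; (b) mCPBA (1.0 equiv), CH2Cl2, −20 °C, cold filtration, switch to toluene; (c) 9-amino(9-deoxy)epi-quinidine 3,5-bis(trifluoromethyl)phenyl squaramide (20 mol%), H2O (1.1 equiv), toluene, −30 °C
Reagents that add atoms: 3-chloroperoxybenzoic acid, OOC(=O)c1cccc(Cl)c1; water, O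
Why: Proposed new method: Ag2O dehydrogenates only the free catechol to o-quinone 8, the peracid adds to one carbonyl and acyl migration (Baeyer–Villiger type, the same product from either carbonyl) gives the seven-membered muconic anhydride 9, which keeps both carboxyls masked so that no free acid can cyclise before the catalyst is present. The quinuclidine nitrogen then assists attack of water at the unhindered CH=-side carbonyl, which releases the methoxy-side carboxylate as a chiral ammonium ion pair while the squaramide hydrogen-bonds the newly formed neutral CO2H and activates the C(CO2Me)=CH–CO2H unit; the carboxylate oxygen adds to the ester-bearing carbon and the ammonium protonates the resulting enol to create the CH2. The closest known reaction types are peracid or metal-mediated intradiol cleavage of catechols to cis,cis-muconic acids, acid-induced and enzymatic muconate-to-muconolactone cycloisomerisation, cinchona-catalysed opening of cyclic anhydrides and bifunctional amine/hydrogen-bond-donor catalysed intramolecular oxa-Michael addition, but their merger with enantiocontrol at a quaternary carbon has no precedent. The butenolide closes 5-exo-trig, which the chain-cis geometry of the C3=C4 alkene inherited from the arene makes possible, and this mode should beat 6-endo attack at the CH terminus as in muconate lactonisations generally. C5 is the only new stereocentre and is set purely by the catalyst, which decides the alkene face reached by the ion-paired carboxylate, since the flat substrate has no bias of its own. The constitutional selectivity is secured by the substrate, because the other carboxyl could add only to the aryl-bearing carbon of the tetrasubstituted, methoxy-donated push–pull alkene, which is hindered and electron-rich, and because the benzyl-capped second catechol cannot form a quinone.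

Step 5
Reactants: 11 2-[(2R)-3-[3,4-bis(benzyloxy)phenyl]-4-methoxy-2-(methoxycarbonyl)-5-oxo-2,5-dihydrofuran-2-yl]acetic acid
Product: 12 1,3-dioxoisoindolin-2-yl ester of acid 11 (C5 still R)
Conditions: N-hydroxyphthalimide (1.1 equiv), DIC (1.1 equiv), DMAP (5 mol%), CH2Cl2, 0 °C to rt
Reagents that add atoms: N-hydroxyphthalimide, ON1C(=O)c2ccccc2C1=O
Why: Carbodiimide (Steglich-type) esterification works without strong base, so the CH2 next to the activated carbonyl is not enolised and the C5–O1 bond is not lost by retro-oxa-Michael elimination.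

Step 6
Reactants: 13 4-iodophenol; 14 3-methylbut-2-enal
Product: 15 6-iodo-2,2-dimethyl-2H-chromene
Conditions: PhB(OH)2 (1 equiv), AcOH, toluene, reflux, Dean–Stark trap
Reagents that add atoms: none
Why: Boronic acid-templated ortho-condensation of a phenol with an enal gives an o-quinone methide that closes by oxa-6π electrocyclisation, and the para iodine leaves two equivalent ortho positions, so only one chromene can form.

Step 7
Reactants: 15 6-iodo-2,2-dimethyl-2H-chromene
Product: 16 (3R,4R)-3,4-epoxy-6-iodo-2,2-dimethylchromane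
Conditions: (R,R)-[N,N'-bis(3,5-di-tert-butylsalicylidene)-1,2-cyclohexanediaminato]MnCl (4 mol%), 4-phenylpyridine N-oxide (20 mol%), aq NaOCl (pH 11.3), CH2Cl2, 0 °C
Reagents that add atoms: sodium hypochlorite, [Na+].[O-]Cl
Why: Jacobsen–Katsuki epoxidation, for which cis-alkenes of the 2,2-dimethylchromene class are benchmark substrates; the (R,R)-salen ligand should deliver oxygen to the face that gives the (3R,4R)-epoxide and so sets the chroman C3 stereocentre.

Step 8
Reactants: 16 (3R,4R)-3,4-epoxy-6-iodo-2,2-dimethylchromane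
Product: 17 (3R)-6-iodo-2,2-dimethylchroman-3-ol
Conditions: LiBHEt3 (1.2 equiv), THF, 0 °C; then H2O
Reagents that add atoms: none
Why: SN2 hydride opening of the epoxide occurs at benzylic C4, which is also less hindered than C3 beside the quaternary C2, so the C3–O bond is never broken, the (3R) configuration is kept, and the aryl iodide is too slow to react at this temperature.

Step 9
Reactants: 12 1,3-dioxoisoindolin-2-yl ester of acid 11; 17 (3R)-6-iodo-2,2-dimethylchroman-3-ol
Product: 18 methyl (2R)-3-[3,4-bis(benzyloxy)phenyl]-2-{[(3R)-3-hydroxy-2,2-dimethylchroman-6-yl]methyl}-4-methoxy-5-oxo-2,5-dihydrofuran-2-carboxylate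
Conditions: NiBr2·dme (10 mol%), 4,4'-di-tert-butyl-2,2'-bipyridine (10 mol%), Zn (2 equiv), DMA, 25 °C
Reagents that add atoms: none
Why: Nickel-catalysed decarboxylative cross-electrophile coupling of an N-hydroxyphthalimide ester with an aryl iodide: single-electron reduction releases phthalimide anion, CO2 and the primary CH2 radical, which the aryl–nickel intermediate captures before reductive elimination, under base-free conditions that tolerate the hindered free alcohol and touch neither stereocentre.

Step 10
Reactants: 18 methyl (2R)-3-[3,4-bis(benzyloxy)phenyl]-2-{[(3R)-3-hydroxy-2,2-dimethylchroman-6-yl]methyl}-4-methoxy-5-oxo-2,5-dihydrofuran-2-carboxylate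
Product: 19 methyl (2R)-3-(3,4-dihydroxyphenyl)-2-{[(3R)-3-hydroxy-2,2-dimethylchroman-6-yl]methyl}-4-methoxy-5-oxo-2,5-dihydrofuran-2-carboxylate (CNP0289675.3)
Conditions: H2 (1 atm), Pd/C, EtOAc–MeOH, rt
Reagents that add atoms: none
Why: Catalytic hydrogenolysis removes both aryl benzyl ethers, while the tetrasubstituted conjugated C3=C4 alkene, the lactone, the methyl ester and both stereocentres should be inert under one atmosphere of hydrogen.

Compound list
1 | methyl 3,4-dihydroxy-5-methoxybenzoate | COC(=O)c1cc(O)c(O)c(OC)c1 | starting material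
2 | methyl 3,4-bis[(tert-butyldimethylsilyl)oxy]-5-methoxybenzoate | COC(=O)c1cc(O[Si](C)(C)C(C)(C)C)c(O[Si](C)(C)C(C)(C)C)c(OC)c1 | intermediate
3 | 4-bromo-1,2-bis(benzyloxy)benzene | Brc1ccc(OCc2ccccc2)c(OCc2ccccc2)c1 | starting material
4 | arylmagnesium chloride of 2, metal between ester and OMe | COC(=O)c1cc(O[Si](C)(C)C(C)(C)C)c(O[Si](C)(C)C(C)(C)C)c(OC)c1[Mg]Cl | intermediate
5 | arylzinc chloride of 2, metal between ester and OMe | COC(=O)c1cc(O[Si](C)(C)C(C)(C)C)c(O[Si](C)(C)C(C)(C)C)c(OC)c1[Zn]Cl | intermediate
6 | methyl 2-[3,4-bis(benzyloxy)phenyl]-4,5-bis[(tert-butyldimethylsilyl)oxy]-3-methoxybenzoate | COC(=O)c1cc(O[Si](C)(C)C(C)(C)C)c(O[Si](C)(C)C(C)(C)C)c(OC)c1-c1ccc(OCc2ccccc2)c(OCc2ccccc2)c1 | intermediate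
7 | methyl 2-[3,4-bis(benzyloxy)phenyl]-4,5-dihydroxy-3-methoxybenzoate | COC(=O)c1cc(O)c(O)c(OC)c1-c1ccc(OCc2ccccc2)c(OCc2ccccc2)c1 | intermediate
8 | methyl 6-[3,4-bis(benzyloxy)phenyl]-5-methoxy-3,4-dioxocyclohexa-1,5-diene-1-carboxylate | COC(=O)C1=CC(=O)C(=O)C(OC)=C1c1ccc(OCc2ccccc2)c(OCc2ccccc2)c1 | intermediate
9 | methyl 5-[3,4-bis(benzyloxy)phenyl]-6-methoxy-2,7-dioxo-2,7-dihydrooxepine-4-carboxylate | COC(=O)C1=CC(=O)OC(=O)C(OC)=C1c1ccc(OCc2ccccc2)c(OCc2ccccc2)c1 | intermediate
10 | (2E,4E)-3-[3,4-bis(benzyloxy)phenyl]-2-methoxy-4-(methoxycarbonyl)hexa-2,4-dienedioic acid (chain cis at both double bonds) | OC(=O)/C(OC)=C(c1ccc(OCc2ccccc2)c(OCc2ccccc2)c1)\C(C(=O)OC)=C/C(=O)O | intermediate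
11 | 2-[(2R)-3-[3,4-bis(benzyloxy)phenyl]-4-methoxy-2-(methoxycarbonyl)-5-oxo-2,5-dihydrofuran-2-yl]acetic acid | COC(=O)[C@]1(CC(=O)O)OC(=O)C(OC)=C1c1ccc(OCc2ccccc2)c(OCc2ccccc2)c1 | intermediate
12 | 1,3-dioxoisoindolin-2-yl 2-[(2R)-3-[3,4-bis(benzyloxy)phenyl]-4-methoxy-2-(methoxycarbonyl)-5-oxo-2,5-dihydrofuran-2-yl]acetate | COC(=O)[C@]1(CC(=O)ON2C(=O)c3ccccc3C2=O)OC(=O)C(OC)=C1c1ccc(OCc2ccccc2)c(OCc2ccccc2)c1 | intermediate
13 | 4-iodophenol | Oc1ccc(I)cc1 | starting material
14 | 3-methylbut-2-enal | CC(C)=CC=O | starting material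
15 | 6-iodo-2,2-dimethyl-2H-chromene | CC1(C)C=Cc2cc(I)ccc2O1 | intermediate
16 | (3R,4R)-3,4-epoxy-6-iodo-2,2-dimethylchromane | Ic1ccc2c(c1)[C@H]1O[C@H]1C(C)(C)O2 | intermediate
17 | (3R)-6-iodo-2,2-dimethylchroman-3-ol | Ic1ccc2c(c1)C[C@@H](O)C(C)(C)O2 | intermediate
18 | methyl (2R)-3-[3,4-bis(benzyloxy)phenyl]-2-{[(3R)-3-hydroxy-2,2-dimethylchroman-6-yl]methyl}-4-methoxy-5-oxo-2,5-dihydrofuran-2-carboxylate | COC(=O)[C@]1(Cc2ccc3c(c2)C[C@@H](O)C(C)(C)O3)OC(=O)C(OC)=C1c1ccc(OCc2ccccc2)c(OCc2ccccc2)c1 | intermediate
19 | methyl (2R)-3-(3,4-dihydroxyphenyl)-2-{[(3R)-3-hydroxy-2,2-dimethylchroman-6-yl]methyl}-4-methoxy-5-oxo-2,5-dihydrofuran-2-carboxylate | COC(=O)[C@]1(Cc2ccc3c(c2)C[C@@H](O)C(C)(C)O3)OC(=O)C(OC)=C1c1ccc(O)c(O)c1 | target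

Total step count: 10. Longest linear sequence: 7 steps (steps 1, 2, 3, 4, 5, 9, 10). The chromanol branch (steps 6–8) joins at step 9.

Steps most likely to fail

Step 4. Facial selectivity may be poor. The diacid may cyclise without the catalyst. The acidic product may tie up the amine and slow turnover. Closure at the CH terminus may also compete.
- The fallback uses only known chemistry, sets out from 7 and comes back at 11.
- 7 is taken through 8 and 9 as before, and the anhydride is hydrolysed in aqueous THF to 10.
- Warming in acetic acid closes the lactone without chiral control to the racemic butenolide acid F1.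
- One equivalent of 1-phenylethylamine of the appropriate handedness gives diastereomeric salts, and the salt of the (R)-acid F2 is enriched by fractional crystallisation. The amine enantiomer used is the one that makes this salt the less soluble partner.
- Dilute HCl then liberates 11.

Step 9. The primary radical beside C5 may add to the neighbouring C3=C4 double bond (3-exo closure, then vinyl shift with ring enlargement) faster than nickel captures it. The activated ester may also lose the lactone oxygen by retro-oxa-Michael elimination.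
- The fallback sets out from 12 and 17 and comes back at 18. It replaces radical arylation by a very fast radical trap followed by polar bond formation.
- Visible-light reduction of 12 [Ru(bpy)3(PF6)2, Hantzsch ester, CH2Cl2] is run with excess TEMPO, which captures primary radicals close to the diffusion limit. This gives the alkoxyamine F3.
- mCPBA oxidation with Cope-type elimination gives the aldehyde F4, which is used at once.
- 17 is turned with two equivalents of iPrMgCl·LiCl into the alkoxide-bearing aryl Grignard reagent F5.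
- F5 is added at −78 °C to F4 to give the benzylic carbinol F6. The epimer mixture at the new carbinol carbon is of no consequence.
- Ionic hydrogenation of this p-alkoxybenzylic alcohol (Et3SiH, TFA, CH2Cl2, 0 °C) gives 18.

Step 2. Deprotonation may be incomplete or wrongly placed, or the arylmagnesium may attack the methyl ester.
- The fallback sets out from 1 and comes back at 7. It replaces deprotonation by electrophilic substitution with a blocking halogen.
- Bromination of 1 (NBS, CHCl3) at the intrinsically preferred site next to the free OH gives the bromocatechol F7.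
- 2,2-Dimethoxypropane and TsOH give the acetonide F8.
- The only remaining ring C–H, the one between ester and OMe, is iodinated (NIS, catalytic TFA, MeCN) to the bromo iodide F9.
- Suzuki coupling at the more reactive carbon–iodine bond with commercial 3,4-bis(benzyloxy)phenylboronic acid F10 [PdCl2(dppf), K2CO3, dioxane–H2O, 60 °C] gives the bromo biaryl F11.
- Homogeneous hydrodebromination [Pd(PPh3)4, HCO2Na, DMF] gives the biaryl acetonide F12.
- TFA–H2O unmasks 7.

Further compounds
F1 | step 4 | racemic 2-[3-[3,4-bis(benzyloxy)phenyl]-4-methoxy-2-(methoxycarbonyl)-5-oxo-2,5-dihydrofuran-2-yl]acetic acid | COC(=O)C1(CC(=O)O)OC(=O)C(OC)=C1c1ccc(OCc2ccccc2)c(OCc2ccccc2)c1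
F2 | step 4 | 1-phenylethylammonium salt of (R)-acid 11 (one amine enantiomer, whose configuration the SMILES omits) | COC(=O)[C@]1(CC(=O)[O-])OC(=O)C(OC)=C1c1ccc(OCc2ccccc2)c(OCc2ccccc2)c1.CC([NH3+])c1ccccc1
F3 | step 9 | methyl (2S)-3-[3,4-bis(benzyloxy)phenyl]-4-methoxy-5-oxo-2-{[(2,2,6,6-tetramethylpiperidin-1-yl)oxy]methyl}-2,5-dihydrofuran-2-carboxylate (same spatial arrangement as 11, descriptor changed by priority only) | COC(=O)[C@]1(CON2C(C)(C)CCCC2(C)C)OC(=O)C(OC)=C1c1ccc(OCc2ccccc2)c(OCc2ccccc2)c1
F4 | step 9 | methyl (2S)-3-[3,4-bis(benzyloxy)phenyl]-2-formyl-4-methoxy-5-oxo-2,5-dihydrofuran-2-carboxylate | COC(=O)[C@]1(C=O)OC(=O)C(OC)=C1c1ccc(OCc2ccccc2)c(OCc2ccccc2)c1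
F5 | step 9 | chloromagnesium alkoxide of (3R)-6-(chloromagnesio)-2,2-dimethylchroman-3-ol | Cl[Mg]c1ccc2c(c1)C[C@@H](O[Mg]Cl)C(C)(C)O2
F6 | step 9 | methyl 3-[3,4-bis(benzyloxy)phenyl]-2-{hydroxy[(3R)-3-hydroxy-2,2-dimethylchroman-6-yl]methyl}-4-methoxy-5-oxo-2,5-dihydrofuran-2-carboxylate, ring stereocentre as in 11, carbinol carbon as epimer mixture | COC(=O)[C@]1(C(O)c2ccc3c(c2)C[C@@H](O)C(C)(C)O3)OC(=O)C(OC)=C1c1ccc(OCc2ccccc2)c(OCc2ccccc2)c1
F7 | step 2 | methyl 2-bromo-3,4-dihydroxy-5-methoxybenzoate | COC(=O)c1cc(OC)c(O)c(O)c1Br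
F8 | step 2 | methyl 4-bromo-7-methoxy-2,2-dimethyl-1,3-benzodioxole-5-carboxylate | COC(=O)c1cc(OC)c2OC(C)(C)Oc2c1Br
F9 | step 2 | methyl 4-bromo-6-iodo-7-methoxy-2,2-dimethyl-1,3-benzodioxole-5-carboxylate | COC(=O)c1c(I)c(OC)c2OC(C)(C)Oc2c1Br
F10 | step 2 | 3,4-bis(benzyloxy)phenylboronic acid | OB(O)c1ccc(OCc2ccccc2)c(OCc2ccccc2)c1
F11 | step 2 | methyl 6-[3,4-bis(benzyloxy)phenyl]-4-bromo-7-methoxy-2,2-dimethyl-1,3-benzodioxole-5-carboxylate | COC(=O)c1c(-c2ccc(OCc3ccccc3)c(OCc3ccccc3)c2)c(OC)c2OC(C)(C)Oc2c1Br
F12 | step 2 | methyl 6-[3,4-bis(benzyloxy)phenyl]-7-methoxy-2,2-dimethyl-1,3-benzodioxole-5-carboxylate | COC(=O)c1cc2OC(C)(C)Oc2c(OC)c1-c1ccc(OCc2ccccc2)c(OCc2ccccc2)c1
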